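**Retrosynthetic overview**
1. Feature: ring A is a phloroglucinol whose C4a carries the C4 ketone, so C4–C4a–C5–C6–C7–C8–C8a is a folded tetraketide chain and ring A can be made by joining C4a to C8a.
2. Ring C is disconnected last at O1–C2: acid opens a C2/C3 acetonide at benzylic C2, an ortho hydroxyl of ring A closes the ring trans to the C3 hydroxyl, and the MOM groups fall off.
3. Ring A is disconnected at C4a–C8a: magnesium-mediated Claisen cyclisation of a methyl 3,5,7-trioxoheptanoate bearing the (4R,5S)-dioxolane. The chain comes from the dioxolane Weinreb amide and the dianion of a dioxinone-masked diketide, unmasked by methanolysis.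
4. C3 (and C2 provisionally) come from an Evans syn-glycolate aldol on the ring B aldehyde, which is built from resorcinol by three MOM-directed lithiations (geranyl, prenyl, formyl).
5. Order of rings: ring B (resorcinol), ring A (step 13), ring C (step 14).

Key step: step 13

Assumption: the SMILES is read as the (2R,3R)-trans-dihydroflavonol; 2-[(tert-butyldimethylsilyl)oxy]acetic acid and (R)-4-benzyl-1,3-oxazolidin-2-one are taken as purchasable.
Abbreviation: Ar = 3-[(2E)-3,7-dimethylocta-2,6-dienyl]-2,4-bis(methoxymethoxy)-5-(3-methylbut-2-enyl)phenyl; flavonoid numbering (O1, C2, C3, C4, C4a, C5 to C8, C8a) is used for the chain atoms.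

**Route**

Step 1
Reactants: 1 resorcinol
Product: 2 1,3-bis(methoxymethoxy)benzene
Conditions: MOMCl (2.5 equiv), i-Pr2NEt (3 equiv), CH2Cl2, 0 °C to rt
Reagents that add atoms: chloromethyl methyl ether, COCCl
Why: Double O-alkylation of the phenols with MOMCl under amine base (Williamson-type ether formation) is routine and installs the groups that direct all three later ring metalations.

Step 2
Reactants: 2 1,3-bis(methoxymethoxy)benzene; 3 geranyl bromide
Product: 5 2-geranyl-1,3-bis(methoxymethoxy)benzene, via aryllithium 4 (not isolated)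
Conditions: n-BuLi (1.1 equiv), THF, 0 °C to rt; CuBr·SMe2 (10 mol%), 3, −78 °C to rt
Reagents that add atoms: none
Why: Directed ortho-metalation takes place at the position flanked by both OMOM groups, and copper-catalysed allylic substitution of aryllithium 4 with the primary allylic bromide occurs at the α-carbon without allylic transposition, so the E-olefin of the geranyl chain is kept.

Step 3
Reactants: 5 2-geranyl-1,3-bis(methoxymethoxy)benzene; 6 prenyl bromide
Product: 8 2-geranyl-1,3-bis(methoxymethoxy)-4-prenylbenzene, via aryllithium 7 (not isolated)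
Conditions: n-BuLi (1.2 equiv), TMEDA, THF, 0 °C; CuBr·SMe2 (10 mol%), 6, −78 °C to rt
Reagents that add atoms: none
Why: A second directed ortho-metalation can only occur ortho to an OMOM group (the two open positions are equivalent by symmetry), and the same copper-catalysed SN2 coupling delivers the prenyl group.

Step 4
Reactants: 8 2-geranyl-1,3-bis(methoxymethoxy)-4-prenylbenzene
Product: 10 aldehyde ArCHO, via aryllithium 9 (not isolated)
Conditions: n-BuLi (1.2 equiv), TMEDA, THF, −20 to 0 °C; DMF, −78 °C to rt; H2O
Reagents that add atoms: N,N-dimethylformamide, CN(C)C=O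
Why: The single remaining position ortho to an OMOM group is lithiated by n-BuLi/TMEDA through coordination to the acetal oxygens, which is expected to be faster than removal of a benzylic–allylic proton, and the aryllithium is formylated by DMF.

Step 5
Reactants: 11 2-[(tert-butyldimethylsilyl)oxy]acetic acid; 12 (R)-4-benzyl-1,3-oxazolidin-2-one
Product: 14 (R)-4-benzyl-3-{[(tert-butyldimethylsilyl)oxy]acetyl}-1,3-oxazolidin-2-one, via mixed pivalic anhydride 13 (not isolated)
Conditions: t-BuCOCl, Et3N, THF, −20 °C; 12, LiCl, −20 °C to rt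
Reagents that add atoms: none
Why: N-Acylation of the oxazolidinone by the mixed pivalic anhydride under LiCl/Et3N activation is the standard mild route to glycolyl imides and takes place at the less hindered glycolyl carbonyl.

Step 6
Reactants: 14 glycolyl imide; 10 aldehyde ArCHO
Product: 16 (R)-4-benzyl-3-[(2R,3S)-3-Ar-2-(tert-butyldimethylsilyloxy)-3-hydroxypropanoyl]-1,3-oxazolidin-2-one, via Z-boron enolate 15 (not isolated)
Conditions: Bu2BOTf (1.2 equiv), Et3N (1.4 equiv), CH2Cl2, −78 to 0 °C; 10, −78 to 0 °C; pH 7 phosphate buffer, MeOH, 30% H2O2, 0 °C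
Reagents that add atoms: none
Why: Evans syn-aldol: soft enolisation gives the Z-boron enolate, which reacts through a closed chair (Zimmerman–Traxler) transition state with the imide dipoles opposed so that the aldehyde adds to the enolate face away from the (R)-benzyl group, setting C3 as R and the benzylic carbon C2 as S (2,3-syn).

Step 7
Reactants: 16 syn-aldol imide
Product: 17 (2R,3S)-3-Ar-2-(tert-butyldimethylsilyloxy)-3-hydroxy-N-methoxy-N-methylpropanamide
Conditions: MeNHOMe·HCl (3 equiv), AlMe3 (3 equiv), CH2Cl2, −20 to 0 °C; aq potassium sodium tartrate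
Reagents that add atoms: N,O-dimethylhydroxylamine hydrochloride, CNOC.Cl
Why: Aluminium amide transamidation (Weinreb amide formation) cleaves the exocyclic imide carbonyl selectively, assisted by the free β-hydroxyl as its aluminium alkoxide, and releases the auxiliary without touching the two stereocenters.

Step 8
Reactants: 17 silyl ether Weinreb amide
Product: 18 (2R,3S)-3-Ar-2,3-dihydroxy-N-methoxy-N-methylpropanamide
Conditions: Bu4NF (1.2 equiv), THF, 0 °C
Reagents that add atoms: none
Why: Fluoride-induced cleavage of the silicon–oxygen bond frees the C3 hydroxyl under conditions that leave the aryl MOM ethers, the olefins and the amide untouched.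

Step 9
Reactants: 18 diol Weinreb amide
Product: 19 (4R,5S)-5-Ar-N-methoxy-N,2,2-trimethyl-1,3-dioxolane-4-carboxamide
Conditions: 2-methoxypropene (3 equiv), PPTS (5 mol%), CH2Cl2, 0 °C to rt
Reagents that add atoms: 2-methoxypropene, COC(C)=C
Why: Acid-catalysed acetalisation of the syn-diol with the enol ether gives the five-membered acetonide, which for a syn (threo) diol is the trans-dioxolane and therefore the thermodynamically favoured diastereomer, under acid too weak to cleave aryl MOM ethers.

Step 10
Reactants: 20 2,2,6-trimethyl-4H-1,3-dioxin-4-one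
Product: 22 2,2-dimethyl-6-(2-oxopropyl)-4H-1,3-dioxin-4-one, via lithium dienolate 21 (not isolated)
Conditions: LiN(SiMe3)2 (1.0 equiv), THF, −78 °C; AcCl (0.5 equiv), −78 °C; AcOH
Reagents that add atoms: acetyl chloride, CC(=O)Cl
Why: The lithium dienolate of the dioxinone is acylated at its γ-carbon (vinylogous Claisen condensation), and using half an equivalent of acetyl chloride lets the second equivalent of dienolate absorb the proton of the more acidic product.

Step 11
Reactants: 22 keto-dioxinone; 19 dioxolane Weinreb amide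
Product: 24 6-{4-[(4R,5S)-5-Ar-2,2-dimethyl-1,3-dioxolan-4-yl]-2,4-dioxobutyl}-2,2-dimethyl-4H-1,3-dioxin-4-one, via dilithium dianion 23 (not isolated)
Conditions: LiN(i-Pr)2 (2.1 equiv per 22), THF, −78 to −40 °C; 19 (0.67 equiv), −78 to −20 °C; AcOH, −78 °C
Reagents that add atoms: none
Why: Claisen-type C-acylation at the terminal, last-formed and most nucleophilic carbon of dianion 23 by the Weinreb amide, whose chelated tetrahedral adduct survives until the quench so that neither over-addition nor proton transfer from the diketone product can occur, while at −78 °C acylation should outrun deprotonation at C3.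

Step 12
Reactants: 24 diketo-dioxinone
Product: 26 methyl 7-[(4R,5S)-5-Ar-2,2-dimethyl-1,3-dioxolan-4-yl]-3,5,7-trioxoheptanoate, via acylketene 25 (not isolated)
Conditions: MeOH (20 equiv), toluene, 110 °C, sealed tube, 1 h; concentrate, use crude
Reagents that add atoms: methanol, CO
Why: Thermal retro-hetero-Diels–Alder fragmentation of the dioxinone expels acetone to give acylketene 25, which is captured by the excess methanol faster than by its own enol oxygen to give the β-keto ester terminus.

Step 13
Reactants: 26 triketo ester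
Product: 28 [(4R,5S)-5-Ar-2,2-dimethyl-1,3-dioxolan-4-yl](2,4,6-trihydroxyphenyl)methanone, via acylcyclohexanetrione tautomer 27 (not isolated)
Conditions: Mg(OMe)2 (8 equiv), MeOH, rt to 40 °C, argon; then cold 0.5 M HCl to pH 4
Reagents that add atoms: none
Why: Mg(OMe)2 turns the triketo ester into a magnesium-chelated polyenolate whose C4/C5 β-diketonate carbon C4a adds to the ester carbon C8a, methoxide leaves, and the 2-acylcyclohexane-1,3,5-trione 27 so formed enolises irreversibly to the phloroglucinol, which pulls the sequence forward. The closest known reaction type is the magnesium-alkoxide Claisen cyclisation of 3,5,7-triketo esters (and of the isomeric 6-acylmethyl-4-hydroxy-2-pyranones, which open to the same chelate) to acylphloroglucinols. Ring A closes in a 6-exo-trig mode, the ring being C4a–C5–C6–C7–C8–C8a with the ester C=O exocyclic, and the C4a–C8a bond is the one skeletal bond made. No stereocenter is created; C3 of the dioxolane is a spectator that is kept from enolising because C4 is locked in the chelated enolate towards C4a and because the trans-dioxolane is the thermodynamically preferred diastereomer. The selectivity needed is Claisen against aldol folding (C4a onto C8a rather than C8 onto C4, which would give a resorcylate): divalent magnesium ties the C4 carbonyl into a six-membered β-diketonate chelate, lowering its electrophilicity, the α-branched dioxolane shields it, and the unchelated ester carbonyl remains the reachable electrophile. The two hydroxyls ortho to the ketone of 28 are equivalent, so no regiochemical choice is passed on to the closure of ring C.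

Step 14
Reactants: 28 acylphloroglucinol acetonide
Product: 30 target (2R,3R)-dihydroflavonol, via bis-MOM dihydroflavonol 29 (not isolated)
Conditions: 3 M aq HCl–MeOH (1:5), degassed, rt, then 45 °C
Reagents that add atoms: none
Why: Acid-mediated SN1 ring closure followed by acetal solvolysis: protonation opens the dioxolane at the benzylic C2–O bond, whose cation is stabilised by the ortho and para oxygens of ring B, an ortho hydroxyl of ring A captures it in a six-membered closure anti to the C3 oxygen to give the diequatorial 2,3-trans ring C (C2 becomes R under kinetic and thermodynamic trans preference, C3 is untouched and stays R), as in the acid cyclisation of 2'-hydroxychalcone epoxides to trans-dihydroflavonols, and the same acid then solvolyses the two aryl MOM ethers.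

**Compound list**

1 | resorcinol (benzene-1,3-diol) | Oc1cccc(O)c1 | starting material
2 | 1,3-bis(methoxymethoxy)benzene | COCOc1cccc(OCOC)c1 | intermediate
3 | geranyl bromide, (2E)-1-bromo-3,7-dimethylocta-2,6-diene | CC(C)=CCC/C(C)=C/CBr | starting material
4 | 2-lithio-1,3-bis(methoxymethoxy)benzene (not isolated) | [Li]c1c(OCOC)cccc1OCOC | intermediate
5 | 2-[(2E)-3,7-dimethylocta-2,6-dienyl]-1,3-bis(methoxymethoxy)benzene | CC(C)=CCC/C(C)=C/Cc1c(OCOC)cccc1OCOC | intermediate
6 | prenyl bromide, 1-bromo-3-methylbut-2-ene | CC(C)=CCBr | starting material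
7 | 4-lithio derivative of 5 (not isolated) | CC(C)=CCC/C(C)=C/Cc1c(OCOC)c([Li])ccc1OCOC | intermediate
8 | 2-[(2E)-3,7-dimethylocta-2,6-dienyl]-1,3-bis(methoxymethoxy)-4-(3-methylbut-2-enyl)benzene | CC(C)=CCC/C(C)=C/Cc1c(OCOC)c(CC=C(C)C)ccc1OCOC | intermediate
9 | aryllithium ArLi, 6-lithio derivative of 8 (not isolated) | CC(C)=CCC/C(C)=C/Cc1c(OCOC)c(CC=C(C)C)cc([Li])c1OCOC | intermediate
10 | ArCHO, 3-[(2E)-3,7-dimethylocta-2,6-dienyl]-2,4-bis(methoxymethoxy)-5-(3-methylbut-2-enyl)benzaldehyde | CC(C)=CCC/C(C)=C/Cc1c(OCOC)c(CC=C(C)C)cc(C=O)c1OCOC | intermediate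
11 | 2-[(tert-butyldimethylsilyl)oxy]acetic acid | CC(C)(C)[Si](C)(C)OCC(=O)O | starting material
12 | (R)-4-benzyl-1,3-oxazolidin-2-one | O=C1N[C@H](Cc2ccccc2)CO1 | starting material
13 | 2-[(tert-butyldimethylsilyl)oxy]acetic pivalic anhydride (not isolated) | CC(C)(C)[Si](C)(C)OCC(=O)OC(=O)C(C)(C)C | intermediate
14 | (R)-4-benzyl-3-{[(tert-butyldimethylsilyl)oxy]acetyl}-1,3-oxazolidin-2-one | CC(C)(C)[Si](C)(C)OCC(=O)N1[C@H](Cc2ccccc2)COC1=O | intermediate
15 | Z-dibutylboron enolate of 14 (not isolated) | CCCCB(CCCC)O/C(=C\O[Si](C)(C)C(C)(C)C)N1[C@H](Cc2ccccc2)COC1=O | intermediate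
16 | (R)-4-benzyl-3-[(2R,3S)-3-Ar-2-(tert-butyldimethylsilyloxy)-3-hydroxypropanoyl]-1,3-oxazolidin-2-one | CC(C)=CCC/C(C)=C/Cc1c(OCOC)c(CC=C(C)C)cc([C@H](O)[C@@H](O[Si](C)(C)C(C)(C)C)C(=O)N2[C@H](Cc3ccccc3)COC2=O)c1OCOC | intermediate
17 | (2R,3S)-3-Ar-2-(tert-butyldimethylsilyloxy)-3-hydroxy-N-methoxy-N-methylpropanamide | CC(C)=CCC/C(C)=C/Cc1c(OCOC)c(CC=C(C)C)cc([C@H](O)[C@@H](O[Si](C)(C)C(C)(C)C)C(=O)N(C)OC)c1OCOC | intermediate
18 | (2R,3S)-3-Ar-2,3-dihydroxy-N-methoxy-N-methylpropanamide | CC(C)=CCC/C(C)=C/Cc1c(OCOC)c(CC=C(C)C)cc([C@H](O)[C@@H](O)C(=O)N(C)OC)c1OCOC | intermediate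
19 | (4R,5S)-5-Ar-N-methoxy-N,2,2-trimethyl-1,3-dioxolane-4-carboxamide | CC(C)=CCC/C(C)=C/Cc1c(OCOC)c(CC=C(C)C)cc([C@@H]2OC(C)(C)O[C@H]2C(=O)N(C)OC)c1OCOC | intermediate
20 | 2,2,6-trimethyl-4H-1,3-dioxin-4-one | CC1=CC(=O)OC(C)(C)O1 | starting material
21 | lithium dienolate of 20 (not isolated) | C=C1C=C(O[Li])OC(C)(C)O1 | intermediate
22 | 2,2-dimethyl-6-(2-oxopropyl)-4H-1,3-dioxin-4-one | CC(=O)CC1=CC(=O)OC(C)(C)O1 | intermediate
23 | dilithium dianion of 22 (not isolated) | C=C(O[Li])C=C1C=C(O[Li])OC(C)(C)O1 | intermediate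
24 | 6-{4-[(4R,5S)-5-Ar-2,2-dimethyl-1,3-dioxolan-4-yl]-2,4-dioxobutyl}-2,2-dimethyl-4H-1,3-dioxin-4-one | CC(C)=CCC/C(C)=C/Cc1c(OCOC)c(CC=C(C)C)cc([C@@H]2OC(C)(C)O[C@H]2C(=O)CC(=O)CC3=CC(=O)OC(C)(C)O3)c1OCOC | intermediate
25 | acylketene, 7-[(4R,5S)-5-Ar-2,2-dimethyl-1,3-dioxolan-4-yl]-3,5,7-trioxohept-1-en-1-one (not isolated) | CC(C)=CCC/C(C)=C/Cc1c(OCOC)c(CC=C(C)C)cc([C@@H]2OC(C)(C)O[C@H]2C(=O)CC(=O)CC(=O)C=C=O)c1OCOC | intermediate
26 | methyl 7-[(4R,5S)-5-Ar-2,2-dimethyl-1,3-dioxolan-4-yl]-3,5,7-trioxoheptanoate | CC(C)=CCC/C(C)=C/Cc1c(OCOC)c(CC=C(C)C)cc([C@@H]2OC(C)(C)O[C@H]2C(=O)CC(=O)CC(=O)CC(=O)OC)c1OCOC | intermediate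
27 | 2-{[(4R,5S)-5-Ar-2,2-dimethyl-1,3-dioxolan-4-yl]carbonyl}cyclohexane-1,3,5-trione (not isolated) | CC(C)=CCC/C(C)=C/Cc1c(OCOC)c(CC=C(C)C)cc([C@@H]2OC(C)(C)O[C@H]2C(=O)C3C(=O)CC(=O)CC3=O)c1OCOC | intermediate
28 | [(4R,5S)-5-Ar-2,2-dimethyl-1,3-dioxolan-4-yl](2,4,6-trihydroxyphenyl)methanone | CC(C)=CCC/C(C)=C/Cc1c(OCOC)c(CC=C(C)C)cc([C@@H]2OC(C)(C)O[C@H]2C(=O)c3c(O)cc(O)cc3O)c1OCOC | intermediate
29 | (2R,3R)-2-Ar-3,5,7-trihydroxychroman-4-one, the bis-MOM ether of the target (not isolated) | CC(C)=CCC/C(C)=C/Cc1c(OCOC)c(CC=C(C)C)cc([C@H]2Oc3cc(O)cc(O)c3C(=O)[C@@H]2O)c1OCOC | intermediate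
30 | (2R,3R)-2-{3-[(2E)-3,7-dimethylocta-2,6-dienyl]-2,4-dihydroxy-5-(3-methylbut-2-enyl)phenyl}-3,5,7-trihydroxychroman-4-one | CC(C)=CCC/C(C)=C/Cc1c(O)c(CC=C(C)C)cc([C@H]2Oc3cc(O)cc(O)c3C(=O)[C@@H]2O)c1O | target

**Step count**

Total step count: 14. Longest linear sequence: 12 steps (steps 1 to 4, 6 to 9, 11 to 14); steps 5 and 10 are side branches.

**Steps most likely to fail, with fallbacks**

1. Step 13. The polyenolate may fold in the aldol sense (C8 onto C4, leading to a resorcylate) or lactonise through the C5 enol oxygen, and long exposure to methoxide may erode C3 by enolisation with β-elimination of the benzylic oxygen. Fallback, setting out from 19 and coming back at 30: ring A is brought in preformed instead of being folded. Phloroglucinol is converted with MOMCl and i-Pr2NEt into 1,3,5-tris(methoxymethoxy)benzene F1. F1 is lithiated between two OMOM groups (n-BuLi, THF, 0 °C) to 2,4,6-tris(methoxymethoxy)phenyllithium F2. F2 is added to Weinreb amide 19 at −78 °C to give the aryl ketone F3, which is the tris-MOM ether of 28. The acid treatment of step 14, applied to F3, should remove the acetonide and all five MOM groups and close ring C, which rejoins the route at 30.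

2. Step 14. Protic acid may add the freed ortho phenols of ring B across the prenyl and geranyl olefins before the last MOM ether is gone, the benzylic cation may be intercepted by methanol or by a second molecule, and closure may occur with incomplete trans control. Fallback, setting out from 28 and coming back at 30: the endgame is staged so that ring closure and unmasking run by different mechanisms; it makes no compound outside the list (F0). Compound 28 is treated with PPTS in wet MeCN at rt, which should open only the benzylic acetonide and close ring C, and the bis-MOM dihydroflavonol 29 is isolated (and equilibrated to the trans isomer if needed). The two aryl MOM ethers are then removed aprotically with ZnBr2 and n-PrSH in CH2Cl2 at 0 °C. There the methoxymethyl cation is transferred to the thiol within minutes, so no strong protic acid meets the ortho-prenyl phenols.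

3. Step 11. The dianion may act as a base on C3–H of the amide (epimerisation, opening of the dioxolane by β-elimination) or add sluggishly to the α-branched amide, and the diketo-dioxinone may cyclise prematurely during the thermolysis of step 12. Fallback, setting out from 19 and coming back at 26: the chain is built by polyanion chemistry without the dioxinone. The dianion of pentane-2,4-dione (NaH, then n-BuLi, THF, 0 °C) is acylated by 19 to give the 1,3,5-triketone F4. F4 is converted with LiN(i-Pr)2 (3 equiv) into its trianion and carboxylated at the terminal methyl with CO2 at −78 °C to give the 3,5,7-triketo acid F5. Brief treatment of F5 with Me3SiCHN2 in toluene–MeOH at 0 °C gives methyl ester 26, which enters step 13.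

**Further compounds**

F1 | step 13 | 1,3,5-tris(methoxymethoxy)benzene | COCOc1cc(OCOC)cc(OCOC)c1
F2 | step 13 | 2,4,6-tris(methoxymethoxy)phenyllithium | [Li]c1c(OCOC)cc(OCOC)cc1OCOC
F3 | step 13 | [(4R,5S)-5-Ar-2,2-dimethyl-1,3-dioxolan-4-yl][2,4,6-tris(methoxymethoxy)phenyl]methanone | CC(C)=CCC/C(C)=C/Cc1c(OCOC)c(CC=C(C)C)cc([C@@H]2OC(C)(C)O[C@H]2C(=O)c3c(OCOC)cc(OCOC)cc3OCOC)c1OCOC
F0 | step 14 | none | none
F4 | step 11 | 1-[(4R,5S)-5-Ar-2,2-dimethyl-1,3-dioxolan-4-yl]hexane-1,3,5-trione | CC(C)=CCC/C(C)=C/Cc1c(OCOC)c(CC=C(C)C)cc([C@@H]2OC(C)(C)O[C@H]2C(=O)CC(=O)CC(C)=O)c1OCOC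
F5 | step 11 | 7-[(4R,5S)-5-Ar-2,2-dimethyl-1,3-dioxolan-4-yl]-3,5,7-trioxoheptanoic acid | CC(C)=CCC/C(C)=C/Cc1c(OCOC)c(CC=C(C)C)cc([C@@H]2OC(C)(C)O[C@H]2C(=O)CC(=O)CC(=O)CC(=O)O)c1OCOC
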